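## The problem

The target is a (2S)-flavanone. A phloroglucinol-type ring A is fused through C4a–C8a to a dihydropyranone ring C, which carries the 3-hydroxy-4,5-dimethoxyphenyl ring B at C2, and an (E)-geranyl chain sits on C6 between the C5 and C7 hydroxyls. C2 is the only stereocenter, so nothing in the molecule can relay its configuration and it must come from a catalyst. C2 is also fragile: it is a benzylic ether carbon β to the C4 ketone, and base (or prolonged acid) opens ring C by retro-oxa-Michael reaction to an achiral 2'-hydroxychalcone, so it should be made late and never pass through a basic enolate. The geranyl chain rules out hydrogenation, peracids, strong electrophiles and hot acid (its 2,3-alkene cyclises onto a flanking phenol to a chroman). The two methyl ethers of ring B rule out methyl or benzyl protection of the three phenols. Regiochemistry is the second issue, because closure of a free 2,4,6-trioxygenated aryl ketone does not distinguish C6 from C8. The enabling feature is that, at the flavone oxidation level, C4 is a carbonyl carbon between C4a and C3 and C2–C3 is an aryl alkyne bearing ring B; C4 can therefore be carbon monoxide inserted between an aryl iodide at C4a and a terminal alkyne, with O1 closing onto C2. If the iodophenol comes from a phenol that is symmetric about its hydroxyl–geranyl axis, O1 is necessarily para to geranyl and only the 6-geranyl isomer can form.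

## Retrosynthesis

**18 to 17.** The three O–CH2OMe bonds are cut last. MOM is chosen because ring A needs it anyway as the directing group for lithiation, it survives organolithiums, amines, CO/palladium and copper hydride, and it leaves in dilute methanolic acid that an ortho-geranyl phenol tolerates. Methyl, benzyl and allyl ethers are excluded by the ring B methyl ethers, the alkenes and the hydride step respectively. The forward step must be cold and short enough to spare geranyl and C2.

**17 to 15.** The C2–H bond is cut, taking the flavanone back to flavone 15. The neighbouring options are worse here: asymmetric oxa-Michael closure of a simple 2'-hydroxychalcone is reversible and poorly selective, and asymmetric hydrogenation endangers the geranyl alkenes. Flavone 15 is flat, achiral and base-stable. The forward step must deliver hydride 1,4 to one face of C2, leave isolated alkenes alone and release the ketone without a basic enolate; copper hydride with a silane does this through silyl enol ether 16.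

**15 to 8 + 11 + 12.** C4a–C4, C4–C3 and O1–C2 are cut together, giving iodophenol 8, arylacetylene 11 and carbon monoxide 12. Chalcone or diketone routes to a flavone need an acetophenone on ring A and an oxidative cyclisation that geranyl would not survive; this cut needs neither. Each fragment is a single arene. The forward reaction must insert CO before the alkyne couples and must close six-membered; ynone 13 and its amine adduct 14 are the expected intermediates.

**8 to 7.** The C–I bond is cut. Phenol 7 has two equivalent positions ortho to its hydroxyl, so mono-iodination has no regiochemical choice, and the free hydroxyl is para to geranyl. The forward step must iodinate the arene and not the alkenes.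

**7 to 5.** The C–O bond para to geranyl is cut, through arylboronate 6. In 5 that carbon bears the only ring hydrogen without an ortho substituent, which is exactly the site a sterically controlled iridium C–H borylation selects. Carrying a halogen placeholder at that carbon instead would not work: a bromide undergoes exchange with alkyllithiums, and an amide base would deprotonate next to the halogen. Carrying a third protected oxygen costs a protection and a deprotection. The forward step must borylate the arene in the presence of two trisubstituted alkenes.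

**5 to 2 + 3, and 2 to 1.** The aryl–CH2 bond is cut to aryllithium 4 and geranyl bromide 3. Lithiation of 2 between its two MOM ethers is unambiguous, and substitution at the primary carbon of 3 keeps the E alkene. Compound 2 is the bis-MOM ether of resorcinol 1.

**11 to 10 to 9.** The alkyne carbon is removed by one-carbon homologation of aldehyde 10, which is the MOM ether of commercial 3-hydroxy-4,5-dimethoxybenzaldehyde 9. This places ring B's oxygens with no further manipulation.

## Roads not taken

**Alternative 1:** ring A is built last. The cut removes C5–C6, C7–C8 and C4a–C5 and leaves a chiral dihydropyranone that already carries ring B and C2. Forward, irradiation of diazoketone A2 triggers a Wolff rearrangement, and the ketene adds siloxyalkyne A3 in a [2+2], four-electron opening, six-electron closure cascade that should give A1 with C5–OH free and C7–O silylated.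
- Merits: the polarity of A3 fixes geranyl at C6 without relying on symmetry; C2 is set on a small pyranone by established asymmetric chemistry; the end game needs only fluoride, so geranyl never meets acid. In that last respect it is better than the chosen plan.
- Weak points: C2 must survive diazo transfer and ultraviolet light while β to an enone that can open by β-elimination; the enone chromophore of A2 and the alkenes of A3 invite [2+2] photocycloaddition; A3 is a sensitive ynol ether; both partners take several steps.
- Comparison: the chosen plan sets against the cleaner end game a shorter, thermal, convergent assembly from two simple arenes and CO, and a stereocenter that does not exist until one step before the end.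

**Alternative 2:** ring C by [4+2] cycloaddition. The cut removes O1–C2 and C3–C4. Forward, a chiral Brønsted acid ionises acetal A5, and the resulting heterodiene (O1=C8a–C4a=C4–OMe) adds styrene A6 to give the 2,4-cis flavan A4.
- Merits: ring C and C2 arise in one enantioselective step from two separately made arenes, which is more direct than making a flavone and reducing it.
- Weak points: A4 is at the wrong oxidation level at C4, so a benzylic oxidation is needed beside geranyl and three electron-rich rings; the geranyl alkenes are electron-rich 2π partners and acid-sensitive under the ionising conditions; the C5 silyloxy group crowds C4 and the trioxygenated heterodiene is strongly stabilised, which works against rate and facial control.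
- Comparison: equal in convergence, and better in that the stereocenter forms with the ring. The chosen plan answers with the correct oxidation level straight from the key step and no acid or oxidant near geranyl until the final deprotection.

**Alternative 3:** ring C by C–O coupling. The cut removes O1–C8a. Forward, CuI/1,10-phenanthroline/Cs2CO3 couples the (S)-carbinol of bromo diol A8 with its aryl bromide (Ullmann-type etherification). The C2–O bond is untouched, so configuration is retained, giving flavan-4-ol A7, which is then oxidised at C4 and deprotected.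
- Merits: C2 comes from a mature asymmetric reaction on an acyclic carbinol and is carried through without risk; enantiocontrol is more certain than in the chosen plan, and that is its real advantage.
- Weak points: the electron-rich, ortho-substituted aryl bromide needs heat and carbonate base, with a benzylic alkoxide that can eliminate; ring A needs a bromide ortho to the three-carbon chain and meta to geranyl, which is harder to place than the iodine of 8; the route is linear and longer, and the final acid step is the same.
- Comparison: the chosen plan sets against the safer stereochemistry a three-bond, three-component key step and fewer redox operations, at the price of an asymmetric reduction that is less tried on this substitution pattern.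

Key step: step 7

Remark on the chemistry: flavonoid numbering is used (O1, C2, C3, C4, C4a, C5–C8, C8a; ring B primed); geranyl = (2E)-3,7-dimethylocta-2,6-dien-1-yl, MOM = methoxymethyl, dtbpy = 4,4'-di-tert-butyl-2,2'-bipyridine, pin = pinacolato.

Assumption: (S)-DTBM-SEGPHOS is taken to direct hydride to the Re face of C2 (giving 2S) by analogy with β-substituted cyclic enones; the sense is to be checked on 2-phenylchromone first, and the (R)-ligand is used if it proves opposite.

## Route

Step 1
Reactants: 1 resorcinol
Product: 2 1,3-bis(methoxymethoxy)benzene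
Conditions: MOMCl (2.5 equiv), iPr2NEt (3 equiv), CH2Cl2, 0 °C → rt
Reagents that add atoms: chloromethyl methyl ether, COCCl
Why: Williamson-type O-alkylation of both phenols; the MOM ethers serve as base-stable protection and as the directing groups for step 2.

Step 2
Reactants: 2 1,3-bis(methoxymethoxy)benzene; 3 geranyl bromide
Product: 5 2-geranyl-1,3-bis(methoxymethoxy)benzene, via aryllithium 4 (not isolated)
Conditions: n-BuLi (1.1 equiv), THF, 0 °C, 1 h; CuI (10 mol %), then 3, –78 °C → rt
Reagents that add atoms: none
Why: Directed ortho-metalation: both MOM oxygens chelate lithium, so deprotonation occurs only at the carbon between them (4); copper-mediated allylic substitution at the primary carbon of 3 (SN2, not SN2') installs geranyl with the E alkene untouched.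

Step 3
Reactants: 5 2-geranyl-1,3-bis(methoxymethoxy)benzene
Product: 7 4-geranyl-3,5-bis(methoxymethoxy)phenol, via arylboronate 6 (not isolated)
Conditions: [Ir(OMe)(cod)]2 (1.5 mol %), dtbpy (3 mol %), B2pin2 (1.0 equiv), THF, 60 °C; then 30% H2O2, 2 M NaOH, 0 °C
Reagents that add atoms: hydrogen peroxide, OO
Why: Sterically controlled iridium-catalysed aromatic C–H borylation: the ring C–H para to geranyl is the only one without an ortho substituent, and hindered trisubstituted alkenes are poor substrates for (dtbpy)Ir(Bpin)3. Alkaline peroxide then converts C–B into C–O, giving the phenol that is symmetric about its hydroxyl–geranyl axis.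

Step 4
Reactants: 7 4-geranyl-3,5-bis(methoxymethoxy)phenol
Product: 8 4-geranyl-2-iodo-3,5-bis(methoxymethoxy)phenol
Conditions: NIS (1.0 equiv), NaHCO3, CH2Cl2, –40 → 0 °C, dark
Reagents that add atoms: N-iodosuccinimide, O=C1CCC(=O)N1I
Why: Electrophilic aromatic iodination of a phloroglucinol-type phenol, which should react with NIS far faster than an isolated trisubstituted alkene. The two positions ortho to the hydroxyl are equivalent, so one equivalent at low temperature should give a single mono-iodide, the first iodine slowing a second substitution.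

Step 5
Reactants: 9 3-hydroxy-4,5-dimethoxybenzaldehyde
Product: 10 3,4-dimethoxy-5-(methoxymethoxy)benzaldehyde
Conditions: MOMCl (1.5 equiv), iPr2NEt (2 equiv), CH2Cl2, 0 °C → rt
Reagents that add atoms: chloromethyl methyl ether, COCCl
Why: MOM protection of the single phenol, giving ring B the same protecting group as ring A so that one final step unmasks all three hydroxyls.

Step 6
Reactants: 10 3,4-dimethoxy-5-(methoxymethoxy)benzaldehyde
Product: 11 5-ethynyl-1,2-dimethoxy-3-(methoxymethoxy)benzene
Conditions: dimethyl (1-diazo-2-oxopropyl)phosphonate (1.3 equiv), K2CO3 (2 equiv), MeOH, 0 °C → rt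
Reagents that add atoms: dimethyl (1-diazo-2-oxopropyl)phosphonate, COP(=O)(OC)C(=[N+]=[N-])C(C)=O
Why: Ohira–Bestmann modification of the Seyferth–Gilbert homologation: methanolysis of the reagent releases the diazomethylphosphonate anion, which olefinates the aldehyde and loses N2 with 1,2-hydrogen shift to the terminal alkyne. The carbonate base leaves the MOM ether intact.

Step 7
Reactants: 8 4-geranyl-2-iodo-3,5-bis(methoxymethoxy)phenol; 11 5-ethynyl-1,2-dimethoxy-3-(methoxymethoxy)benzene; 12 carbon monoxide
Product: 15 6-geranyl-5,7-bis(methoxymethoxy)-2-[3,4-dimethoxy-5-(methoxymethoxy)phenyl]-4H-chromen-4-one, via ynone 13 (not isolated), via enaminone 14 (not isolated)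
Conditions: PdCl2(PPh3)2 (5 mol %), CO (10 bar), Et2NH, 100 °C, autoclave
Reagents that add atoms: none
Why: This is the known three-component flavone synthesis from an ortho-iodophenol, a terminal alkyne and CO (carbonylative Sonogashira coupling followed by oxa-Michael annulation). Zerovalent palladium, formed by reduction of PdCl2(PPh3)2 in the amine, adds oxidatively to the C–I bond of 8, and CO inserts to give the aroyl complex of divalent palladium, ArC(O)Pd(PPh3)2I (C4a–C4). The amine-deprotonated alkyne 11 then replaces iodide and reductive elimination gives ynone 13 (C4–C3). Et2NH adds to 13 to give β-amino enone 14, and the ortho hydroxyl attacks its β-carbon in a 6-endo-trig addition–elimination (formally the 6-endo-dig oxa-Michael closure of 13) that forms O1–C2, expels Et2NH and closes ring C as the pyranone of 15. No stereocenter is created. Three selectivities are needed: CO insertion before alkyne transfer, which CO pressure and the electron-rich, doubly ortho-oxygenated ArPd(PPh3)2I favour over direct coupling to a 2-arylbenzofuran; alkyne capture of the aroyl complex before aminolysis, helped by the copper-free medium in which the arylacetylene is the better ligand for palladium; and six- over five-membered closure, secured because 14 is electrophilic only at its β-carbon, so the 5-exo aurone path is closed. Ring A regiochemistry is not at stake, since the only free hydroxyl of 8 is para to geranyl, and the MOM ethers, methyl ethers and both alkenes are inert to this basic, non-oxidising medium.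

Step 8
Reactants: 15 6-geranylflavone tris-MOM ether
Product: 17 (2S)-6-geranyl-5,7-bis(methoxymethoxy)-2-[3,4-dimethoxy-5-(methoxymethoxy)phenyl]-2,3-dihydro-4H-chromen-4-one, via silyl enol ether 16 (not isolated)
Conditions: Cu(OAc)2 (5 mol %), (S)-DTBM-SEGPHOS (5.5 mol %), (EtO)2MeSiH (3 equiv), toluene, 0 °C → rt; then NH4F, MeOH, 0 °C
Reagents that add atoms: none
Why: Asymmetric copper hydride conjugate reduction, a known reaction of 2-substituted chromones: bisphosphine-ligated CuH adds hydride to C2 and the ligand decides the face (Re face of C2, O1 > C1' > C3, hence 2S). The copper enolate is silylated to 16, which regenerates CuH, shields C4 from 1,2-reduction and cannot lose O1 by β-elimination. Buffered fluoride then protonates C3 without a basic enolate stage; isolated trisubstituted alkenes and aryl MOM ethers do not react with CuH.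

Step 9
Reactants: 17 (2S)-6-geranylflavanone tris-MOM ether
Product: 18 (2S)-6-geranyl-5,7-dihydroxy-2-(3-hydroxy-4,5-dimethoxyphenyl)-2,3-dihydro-4H-chromen-4-one
Conditions: HCl (2 M in MeOH), THF, 0 °C → rt
Reagents that add atoms: none
Why: Acid-catalysed methanolysis (acetal exchange) of the three MOM ethers, the peri C5 and vinylogous C7 ethers going first. Cold dilute methanolic HCl is the mildest medium that still cleaves the ring B ether while staying clear of geranyl cyclisation onto the new phenols and of acid-mediated ring opening at C2, whose bonds are not touched.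

## Compound list

1 | resorcinol (benzene-1,3-diol) | Oc1cccc(O)c1 | starting material
2 | 1,3-bis(methoxymethoxy)benzene | COCOc1cccc(OCOC)c1 | intermediate
3 | geranyl bromide, (2E)-1-bromo-3,7-dimethylocta-2,6-diene | BrC/C=C(\C)CCC=C(C)C | starting material
4 | [2,6-bis(methoxymethoxy)phenyl]lithium | [Li]c1c(OCOC)cccc1OCOC | intermediate (not isolated)
5 | 2-[(2E)-3,7-dimethylocta-2,6-dien-1-yl]-1,3-bis(methoxymethoxy)benzene | COCOc1cccc(OCOC)c1C/C=C(\C)CCC=C(C)C | intermediate
6 | 2-{4-[(2E)-3,7-dimethylocta-2,6-dien-1-yl]-3,5-bis(methoxymethoxy)phenyl}-4,4,5,5-tetramethyl-1,3,2-dioxaborolane | COCOc1cc(B2OC(C)(C)C(C)(C)O2)cc(OCOC)c1C/C=C(\C)CCC=C(C)C | intermediate (not isolated)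
7 | 4-[(2E)-3,7-dimethylocta-2,6-dien-1-yl]-3,5-bis(methoxymethoxy)phenol | COCOc1cc(O)cc(OCOC)c1C/C=C(\C)CCC=C(C)C | intermediate
8 | 4-[(2E)-3,7-dimethylocta-2,6-dien-1-yl]-2-iodo-3,5-bis(methoxymethoxy)phenol | Oc1cc(OCOC)c(C/C=C(\C)CCC=C(C)C)c(OCOC)c1I | intermediate
9 | 3-hydroxy-4,5-dimethoxybenzaldehyde | COc1cc(C=O)cc(O)c1OC | starting material
10 | 3,4-dimethoxy-5-(methoxymethoxy)benzaldehyde | COc1cc(C=O)cc(OCOC)c1OC | intermediate
11 | 5-ethynyl-1,2-dimethoxy-3-(methoxymethoxy)benzene | C#Cc1cc(OC)c(OC)c(OCOC)c1 | intermediate
12 | carbon monoxide | [C-]#[O+] | starting material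
13 | 1-[3-geranyl-6-hydroxy-2,4-bis(methoxymethoxy)phenyl]-3-[3,4-dimethoxy-5-(methoxymethoxy)phenyl]prop-2-yn-1-one | COc1cc(C#CC(=O)c2c(O)cc(OCOC)c(C/C=C(\C)CCC=C(C)C)c2OCOC)cc(OCOC)c1OC | intermediate (not isolated)
14 | (2E)-3-(diethylamino)-1-[3-geranyl-6-hydroxy-2,4-bis(methoxymethoxy)phenyl]-3-[3,4-dimethoxy-5-(methoxymethoxy)phenyl]prop-2-en-1-one | CCN(CC)/C(=C/C(=O)c1c(O)cc(OCOC)c(C/C=C(\C)CCC=C(C)C)c1OCOC)c1cc(OC)c(OC)c(OCOC)c1 | intermediate (not isolated)
15 | 2-[3,4-dimethoxy-5-(methoxymethoxy)phenyl]-6-[(2E)-3,7-dimethylocta-2,6-dien-1-yl]-5,7-bis(methoxymethoxy)-4H-chromen-4-one | COc1cc(-c2cc(=O)c3c(OCOC)c(C/C=C(\C)CCC=C(C)C)c(OCOC)cc3o2)cc(OCOC)c1OC | intermediate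
16 | (2S)-4-{[diethoxy(methyl)silyl]oxy}-2-[3,4-dimethoxy-5-(methoxymethoxy)phenyl]-6-geranyl-5,7-bis(methoxymethoxy)-2H-chromene | COc1cc([C@@H]2C=C(O[Si](C)(OCC)OCC)c3c(OCOC)c(C/C=C(\C)CCC=C(C)C)c(OCOC)cc3O2)cc(OCOC)c1OC | intermediate (not isolated)
17 | (2S)-2-[3,4-dimethoxy-5-(methoxymethoxy)phenyl]-6-[(2E)-3,7-dimethylocta-2,6-dien-1-yl]-5,7-bis(methoxymethoxy)-2,3-dihydro-4H-chromen-4-one | COc1cc([C@@H]2CC(=O)c3c(OCOC)c(C/C=C(\C)CCC=C(C)C)c(OCOC)cc3O2)cc(OCOC)c1OC | intermediate
18 | (2S)-6-[(2E)-3,7-dimethylocta-2,6-dien-1-yl]-5,7-dihydroxy-2-(3-hydroxy-4,5-dimethoxyphenyl)-2,3-dihydro-4H-chromen-4-one (CNP0228243.1) | COc1cc([C@@H]2CC(=O)c3c(cc(O)c(C/C=C(\C)CCC=C(C)C)c3O)O2)cc(O)c1OC | target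

## Step count and least certain steps

Total: 9 steps. Longest linear sequence: 7 steps (steps 1, 2, 3, 4, 7, 8, 9 from resorcinol); the alkyne arm is 2 steps (5, 6).

**Step 7 (key step).** Four things may go wrong: slow oxidative addition at the electron-rich, doubly ortho-substituted C–I bond; alkyne transfer before CO insertion, followed by closure to a benzofuran; aminolysis of the aroyl complex by the solvent amine; and five-membered closure. The fallback builds the same ynone without palladium or CO, setting out from 8 and 11 and returning at 15. Iodophenol 8 is silylated (TBSCl, imidazole) to the tert-butyldimethylsilyl ether F1. Iodine–magnesium exchange with iPrMgCl·LiCl gives the arylmagnesium chloride F2. Alkyne 11 is deprotonated with n-BuLi to the lithium acetylide F3 and acylated with N-methoxy-N-methylcarbamoyl chloride to the N-methoxy-N-methylpropiolamide F4. Addition of F2 to F4 gives the silyl-protected ynone F5. Acetic acid-buffered TBAF unmasks 13, which is cyclised through 14 with Et2NH to 15.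

**Step 8.** The reduction may be sluggish, because the chromone is a vinylogous ester further deactivated by three oxygen donors and twisted by the C5 MOM ether. Facial selectivity may be poor for the 2-aryl case, and some 1,2-reduction or ring opening of the enolate may occur. The fallback separates reduction from enantiocontrol, setting out from 15 and returning at 17. The achiral system Cu(OAc)2/1,2-bis(diphenylphosphino)benzene/(EtO)2MeSiH gives the racemic silyl enol ether F6, and NH4F in MeOH releases the racemic flavanone tris-MOM ether F7. Kinetic resolution by asymmetric transfer hydrogenation with RuCl[(R,R)-TsDPEN](p-cymene) and HCO2H/Et3N should reduce the (2R)-enantiomer to the cis-(2R,4R)-flavan-4-ol F8 and leave (2S)-17, at the cost of half the material. Transfer hydrogenation does not touch isolated alkenes.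

**Step 3.** The catalyst may engage the alkenes (hydroboration by the pinacolborane formed, or vinylic C–H borylation), or borylation of the electron-rich arene may be too slow at a temperature the chain tolerates. The fallback puts the oxygen in before geranyl, setting out from 2 and returning at 7. Borylation of 2 under the same conditions gives the 3,5-bis(methoxymethoxy)phenylboronate F9, oxidised in the same flask to 3,5-bis(methoxymethoxy)phenol F10. Silylation (iPr3SiCl, imidazole) gives the triisopropylsilyl ether F11, whose bulky, non-directing silyloxy group leaves the site between the MOM ethers as the only good lithiation site. n-BuLi gives the aryllithium F12, which is alkylated with 3 (CuI) to the geranylated silyl ether F13. TBAF then gives 7. This costs two extra steps.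

**Step 9.** The 2,3-alkene of geranyl may cyclise onto the freed C5 or C7 hydroxyl, and acid-mediated ring–chain equilibration may erode the configuration at C2 during the longer exposure needed for the ring B ether. The fallback moves the acid step in front of the stereocenter and ends with fluoride, setting out from 15 and returning at 18. Methanolic HCl on the flat flavone gives the 5,7,3'-trihydroxyflavone F14. TBSOTf/2,6-lutidine gives the tris(tert-butyldimethylsilyl) flavone F15. Reduction as in step 8 proceeds through the silyl enol ether F16 to the (2S)-flavanone tris-silyl ether F17, and Et3N·3HF removes the silyl groups under mildly acidic, non-basic conditions. The fallback removes the risk to C2 but not the chroman risk, which is merely easier to manage on an achiral, crystalline flavone.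

**Step 4.** Iodonium transfer to the trisubstituted alkenes or a second aromatic iodination may compete. The fallback installs iodine by directed metalation instead of an electrophile, setting out from 7 and returning at 8. Dihydropyran/PPTS gives the tetrahydropyranyl ether F18. n-BuLi deprotonates one of the two equivalent positions flanked by the two acetal oxygens to give the aryllithium F19, and I2 at –78 °C gives the iodinated tetrahydropyranyl ether F20. PPTS in MeOH at rt removes the tetrahydropyranyl group selectively in the presence of the aryl MOM ethers.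

## Further compounds

F1 | step 7 | tert-butyl{4-geranyl-2-iodo-3,5-bis(methoxymethoxy)phenoxy}dimethylsilane | CC(C)(C)[Si](C)(C)Oc1cc(OCOC)c(C/C=C(\C)CCC=C(C)C)c(OCOC)c1I
F2 | step 7 | {2-(tert-butyldimethylsilyloxy)-5-geranyl-4,6-bis(methoxymethoxy)phenyl}magnesium chloride | Cl[Mg]c1c(O[Si](C)(C)C(C)(C)C)cc(OCOC)c(C/C=C(\C)CCC=C(C)C)c1OCOC
F3 | step 7 | {[3,4-dimethoxy-5-(methoxymethoxy)phenyl]ethynyl}lithium | [Li]C#Cc1cc(OC)c(OC)c(OCOC)c1
F4 | step 7 | 3-[3,4-dimethoxy-5-(methoxymethoxy)phenyl]-N-methoxy-N-methylprop-2-ynamide | CON(C)C(=O)C#Cc1cc(OC)c(OC)c(OCOC)c1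
F5 | step 7 | 1-[2-(tert-butyldimethylsilyloxy)-5-geranyl-4,6-bis(methoxymethoxy)phenyl]-3-[3,4-dimethoxy-5-(methoxymethoxy)phenyl]prop-2-yn-1-one | COc1cc(C#CC(=O)c2c(O[Si](C)(C)C(C)(C)C)cc(OCOC)c(C/C=C(\C)CCC=C(C)C)c2OCOC)cc(OCOC)c1OC
F6 | step 8 | racemic 4-{[diethoxy(methyl)silyl]oxy}-2-[3,4-dimethoxy-5-(methoxymethoxy)phenyl]-6-geranyl-5,7-bis(methoxymethoxy)-2H-chromene | COc1cc(C2C=C(O[Si](C)(OCC)OCC)c3c(OCOC)c(C/C=C(\C)CCC=C(C)C)c(OCOC)cc3O2)cc(OCOC)c1OC
F7 | step 8 | racemic 2-[3,4-dimethoxy-5-(methoxymethoxy)phenyl]-6-geranyl-5,7-bis(methoxymethoxy)-2,3-dihydro-4H-chromen-4-one | COc1cc(C2CC(=O)c3c(OCOC)c(C/C=C(\C)CCC=C(C)C)c(OCOC)cc3O2)cc(OCOC)c1OC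
F8 | step 8 | (2R,4R)-2-[3,4-dimethoxy-5-(methoxymethoxy)phenyl]-6-geranyl-5,7-bis(methoxymethoxy)-3,4-dihydro-2H-chromen-4-ol | COc1cc([C@H]2C[C@@H](O)c3c(OCOC)c(C/C=C(\C)CCC=C(C)C)c(OCOC)cc3O2)cc(OCOC)c1OC
F9 | step 3 | 2-[3,5-bis(methoxymethoxy)phenyl]-4,4,5,5-tetramethyl-1,3,2-dioxaborolane | COCOc1cc(B2OC(C)(C)C(C)(C)O2)cc(OCOC)c1
F10 | step 3 | 3,5-bis(methoxymethoxy)phenol | COCOc1cc(O)cc(OCOC)c1
F11 | step 3 | [3,5-bis(methoxymethoxy)phenoxy]tri(propan-2-yl)silane | COCOc1cc(O[Si](C(C)C)(C(C)C)C(C)C)cc(OCOC)c1
F12 | step 3 | {2,6-bis(methoxymethoxy)-4-[tri(propan-2-yl)silyloxy]phenyl}lithium | [Li]c1c(OCOC)cc(O[Si](C(C)C)(C(C)C)C(C)C)cc1OCOC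
F13 | step 3 | [4-geranyl-3,5-bis(methoxymethoxy)phenoxy]tri(propan-2-yl)silane | COCOc1cc(O[Si](C(C)C)(C(C)C)C(C)C)cc(OCOC)c1C/C=C(\C)CCC=C(C)C
F14 | step 9 | 6-geranyl-5,7-dihydroxy-2-(3-hydroxy-4,5-dimethoxyphenyl)-4H-chromen-4-one | COc1cc(-c2cc(=O)c3c(O)c(C/C=C(\C)CCC=C(C)C)c(O)cc3o2)cc(O)c1OC
F15 | step 9 | 5,7-bis(tert-butyldimethylsilyloxy)-2-[3-(tert-butyldimethylsilyloxy)-4,5-dimethoxyphenyl]-6-geranyl-4H-chromen-4-one | COc1cc(-c2cc(=O)c3c(O[Si](C)(C)C(C)(C)C)c(C/C=C(\C)CCC=C(C)C)c(O[Si](C)(C)C(C)(C)C)cc3o2)cc(O[Si](C)(C)C(C)(C)C)c1OC
F16 | step 9 | (2S)-5,7-bis(tert-butyldimethylsilyloxy)-2-[3-(tert-butyldimethylsilyloxy)-4,5-dimethoxyphenyl]-4-{[diethoxy(methyl)silyl]oxy}-6-geranyl-2H-chromene | COc1cc([C@@H]2C=C(O[Si](C)(OCC)OCC)c3c(O[Si](C)(C)C(C)(C)C)c(C/C=C(\C)CCC=C(C)C)c(O[Si](C)(C)C(C)(C)C)cc3O2)cc(O[Si](C)(C)C(C)(C)C)c1OC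
F17 | step 9 | (2S)-5,7-bis(tert-butyldimethylsilyloxy)-2-[3-(tert-butyldimethylsilyloxy)-4,5-dimethoxyphenyl]-6-geranyl-2,3-dihydro-4H-chromen-4-one | COc1cc([C@@H]2CC(=O)c3c(O[Si](C)(C)C(C)(C)C)c(C/C=C(\C)CCC=C(C)C)c(O[Si](C)(C)C(C)(C)C)cc3O2)cc(O[Si](C)(C)C(C)(C)C)c1OC
F18 | step 4 | 2-[4-geranyl-3,5-bis(methoxymethoxy)phenoxy]oxane (racemic) | COCOc1cc(OC2CCCCO2)cc(OCOC)c1C/C=C(\C)CCC=C(C)C
F19 | step 4 | {3-geranyl-2,4-bis(methoxymethoxy)-6-(oxan-2-yloxy)phenyl}lithium | [Li]c1c(OC2CCCCO2)cc(OCOC)c(C/C=C(\C)CCC=C(C)C)c1OCOC
F20 | step 4 | 2-[4-geranyl-2-iodo-3,5-bis(methoxymethoxy)phenoxy]oxane (racemic) | COCOc1cc(OC2CCCCO2)c(I)c(OCOC)c1C/C=C(\C)CCC=C(C)C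
A1 | alternative 1 | (2S)-2-[3-(tert-butyldimethylsilyloxy)-4,5-dimethoxyphenyl]-6-geranyl-5-hydroxy-7-(triisopropylsilyloxy)-2,3-dihydro-4H-chromen-4-one | COc1cc([C@@H]2CC(=O)c3c(cc(O[Si](C(C)C)(C(C)C)C(C)C)c(C/C=C(\C)CCC=C(C)C)c3O)O2)cc(O[Si](C)(C)C(C)(C)C)c1OC
A2 | alternative 1 | (2S)-2-[3-(tert-butyldimethylsilyloxy)-4,5-dimethoxyphenyl]-6-(diazoacetyl)-2,3-dihydro-4H-pyran-4-one | COc1cc([C@@H]2CC(=O)C=C(C(=O)C=[N+]=[N-])O2)cc(O[Si](C)(C)C(C)(C)C)c1OC
A3 | alternative 1 | {[(4E)-5,9-dimethyldeca-4,8-dien-1-yn-1-yl]oxy}tri(propan-2-yl)silane | CC(C)[Si](OC#CC/C=C(\C)CCC=C(C)C)(C(C)C)C(C)C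
A4 | alternative 2 | (2S,4S)-5,7-bis(tert-butyldimethylsilyloxy)-2-[3-(tert-butyldimethylsilyloxy)-4,5-dimethoxyphenyl]-6-geranyl-4-methoxy-3,4-dihydro-2H-chromene | COc1cc([C@@H]2C[C@H](OC)c3c(cc(O[Si](C)(C)C(C)(C)C)c(C/C=C(\C)CCC=C(C)C)c3O[Si](C)(C)C(C)(C)C)O2)cc(O[Si](C)(C)C(C)(C)C)c1OC
A5 | alternative 2 | 3,5-bis(tert-butyldimethylsilyloxy)-2-(dimethoxymethyl)-4-geranylphenol | COC(OC)c1c(O)cc(O[Si](C)(C)C(C)(C)C)c(C/C=C(\C)CCC=C(C)C)c1O[Si](C)(C)C(C)(C)C
A6 | alternative 2 | tert-butyl(5-ethenyl-2,3-dimethoxyphenoxy)dimethylsilane | C=Cc1cc(OC)c(OC)c(O[Si](C)(C)C(C)(C)C)c1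
A7 | alternative 3 | (2S)-2-[3,4-dimethoxy-5-(methoxymethoxy)phenyl]-6-geranyl-5,7-bis(methoxymethoxy)-3,4-dihydro-2H-chromen-4-ol (C4 epimers) | COc1cc([C@@H]2CC(O)c3c(cc(OCOC)c(C/C=C(\C)CCC=C(C)C)c3OCOC)O2)cc(OCOC)c1OC
A8 | alternative 3 | (3S)-1-[2-bromo-5-geranyl-4,6-bis(methoxymethoxy)phenyl]-3-[3,4-dimethoxy-5-(methoxymethoxy)phenyl]propane-1,3-diol | COc1cc([C@@H](O)CC(O)c2c(Br)cc(OCOC)c(C/C=C(\C)CCC=C(C)C)c2OCOC)cc(OCOC)c1OC
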